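Ring A of the spiroketal, the oxolane that carries the hexyl tether (O1, C2, C3, C4 and the spiro carbon C5 of the 1,6-dioxaspiro[4.4]nonane), is a γ-lactone in disguise: the ketal carbon C5 is a lactone carbonyl that lacks one C–C bond, and O1–C2 is a C–O bond at a secondary stereocentre. Everything rests on inserting O1 into the C5–C2 bond of an (S)-2-alkylcyclobutanone by Baeyer–Villiger ring expansion, which turns the four-membered carbocycle C2–C3–C4–C5 into the five-membered ring with retention at C2. The precursor is 2-(hex-5-enyl)cyclobutanone from a RAMP-hydrazone alkylation; the lactone carbonyl then takes up the four-carbon arm of ring B, and the alkene later carries the phthalide.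

Key step: step 6

Remark on the chemistry: the two C5 epimers of a 2,7-dialkyl-1,6-dioxaspiro[4.4]nonane interconvert in acid and neither is expected to be strongly favoured, so C5 is set by equilibration, separation and recycling in step 7 and is assumed to hold under the non-acidic steps 8 and 9 (spiroketal numbering: O1, C2 with the tether, C3, C4, spiro C5, O6, C7 with the methyl group, C8, C9).

Step 1
Reactants: 1 (S)-butane-1,3-diol
Product: 2 (S)-4-iodobutan-2-ol
Conditions: I2, PPh3, imidazole, CH2Cl2, 0 °C
Reagents that add atoms: iodine, II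
Why: Appel-type iodination should convert only the unhindered primary hydroxyl, and the secondary carbinol centre (the future C7) is not touched.

Step 2
Reactants: 2 (S)-4-iodobutan-2-ol
Product: 3 (S)-triethyl[(4-iodobutan-2-yl)oxy]silane
Conditions: Et3SiCl, imidazole, CH2Cl2, 0 °C
Reagents that add atoms: chlorotriethylsilane, CC[Si](Cl)(CC)CC
Why: Standard silylation of a secondary alcohol gives a TES ether that should survive iodine–lithium exchange at −78 °C and is shed by the aqueous acid that closes the spiroketal in step 7.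

Step 3
Reactants: 4 cyclobutanone, 5 RAMP, (R)-1-amino-2-(methoxymethyl)pyrrolidine
Product: 6 (R)-N-cyclobutylidene-2-(methoxymethyl)pyrrolidin-1-amine
Conditions: CH2Cl2, 4 Å molecular sieves, rt
Reagents that add atoms: none
Why: Condensation of the ketone with the N-amino auxiliary gives the RAMP hydrazone (first stage of the Enders hydrazone method), and the symmetric ring makes the C=N geometry irrelevant.

Step 4
Reactants: 6 (R)-N-cyclobutylidene-2-(methoxymethyl)pyrrolidin-1-amine, 7 6-bromohex-1-ene
Product: 9 (R)-N-[(2S)-2-(hex-5-en-1-yl)cyclobutylidene]-2-(methoxymethyl)pyrrolidin-1-amine, via lithium azaenolate 8 (not isolated)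
Conditions: LiN(iPr)2, THF, 0 °C; then 7, −95 °C → rt
Reagents that add atoms: none
Why: Enders RAMP-hydrazone α-alkylation, in which the chelated lithium azaenolate is alkylated by the primary bromide on the face left open by the methoxymethyl arm; by the usual model for cyclic ketones (SAMP leads to (R)-2-alkylcycloalkanones) RAMP should set C2 as (S).

Step 5
Reactants: 9 (R)-N-[(2S)-2-(hex-5-en-1-yl)cyclobutylidene]-2-(methoxymethyl)pyrrolidin-1-amine
Product: 10 (S)-2-(hex-5-en-1-yl)cyclobutan-1-one
Conditions: sat. aq. oxalic acid, Et2O, rt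
Reagents that add atoms: water, O
Why: Two-phase oxalic acid hydrolysis of the hydrazone is mild enough to leave the α-stereocentre and the terminal alkene intact, and it returns the auxiliary from the aqueous phase.

Step 6
Reactants: 10 (S)-2-(hex-5-en-1-yl)cyclobutan-1-one
Product: 12 (S)-5-(hex-5-en-1-yl)oxolan-2-one, via Criegee perhydrate 11 (not isolated)
Conditions: 30% aq. H2O2, AcOH, 0 °C
Reagents that add atoms: hydrogen peroxide, OO
Why: Baeyer–Villiger oxidation: hydrogen peroxide adds to the strained carbonyl to give the Criegee perhydrate 11, in which the C5–C2 bond migrates to the proximal peroxide oxygen as water leaves, so that O1 is inserted between C5 and C2. The closest known reaction type is the Baeyer–Villiger ring expansion of 2-substituted cyclobutanones to γ-substituted γ-butyrolactones. The five-membered ring O1–C2–C3–C4–C5 is not closed by a cyclisation but arises by a 1,2-shift that expands the four-membered ring C2–C3–C4–C5 by one atom. No new stereocentre is formed; C2 migrates with retention, so the (S) centre set in step 4 becomes the O1-bearing (S) centre of the target. The step needs regioselectivity (C2 and not C4 must migrate) and chemoselectivity over the terminal alkene; the first is secured by the higher migratory aptitude of the secondary carbon, the second by the strain-accelerated reaction of the cyclobutanone with hydrogen peroxide under conditions that should not epoxidise an isolated alkene.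

Step 7
Reactants: 3 (S)-triethyl[(4-iodobutan-2-yl)oxy]silane, 12 (S)-5-(hex-5-en-1-yl)oxolan-2-one
Product: 16 (2S,5S,7S)-2-(hex-5-en-1-yl)-7-methyl-1,6-dioxaspiro[4.4]nonane, via alkyllithium 13 (not isolated), via lithium lactolate 14 (not isolated), via lactol diol 15 (not isolated)
Conditions: 3, t-BuLi (2 equiv), Et2O, −78 °C; then 12, −78 °C; then 1 M aq. HCl, THF, 0 °C → rt; chromatography
Reagents that add atoms: none
Why: Iodine–lithium exchange gives the alkyllithium, which should add only once to the γ-lactone because the lithium lactolate is stable at −78 °C, and aqueous acid then removes the TES group and closes ring B by acid-catalysed spiroketalisation through the C5 oxocarbenium ion, C2 and C7 being untouched while C5 is set under equilibrating conditions, from which the (5S) epimer (both substituents cis to the oxygen of the other ring) is to be isolated by chromatography and the (5R) epimer returned to the same acid.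

Step 8
Reactants: 16 (2S,5S,7S)-2-(hex-5-en-1-yl)-7-methyl-1,6-dioxaspiro[4.4]nonane, 17 2-bromo-3,5-dimethoxybenzaldehyde
Product: 20 (1S)-1-(2-bromo-3,5-dimethoxyphenyl)-7-[(2S,5S,7S)-7-methyl-1,6-dioxaspiro[4.4]nonan-2-yl]heptan-1-ol, via diethylalkylborane 18 (not isolated), via dialkylzinc 19 (not isolated)
Conditions: Et2BH, Et2O, 0 °C → rt; Et2Zn (neat), 0 °C, then vacuum; then 17, Ti(OiPr)4, (1R,2R)-1,2-bis(trifluoromethanesulfonamido)cyclohexane (8 mol%), toluene, −20 °C; aq. NH4Cl
Reagents that add atoms: none
Why: Anti-Markovnikov hydroboration and boron–zinc exchange give a functionalised dialkylzinc whose titanium/bis(sulfonamide)-catalysed asymmetric addition to the aromatic aldehyde should deliver the alkyl group to the Si face, as the (1R,2R) ligand does with benzaldehyde, so that the benzylic carbinol is set as (S) under catalyst control, independent of the remote spiroketal.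

Step 9
Reactants: 20 (1S)-1-(2-bromo-3,5-dimethoxyphenyl)-7-[(2S,5S,7S)-7-methyl-1,6-dioxaspiro[4.4]nonan-2-yl]heptan-1-ol
Product: 21 (3S)-5,7-dimethoxy-3-{6-[(2S,5S,7S)-7-methyl-1,6-dioxaspiro[4.4]nonan-2-yl]hexyl}-2-benzofuran-1(3H)-one
Conditions: Pd(OAc)2 (5 mol%), Xantphos (6 mol%), CO (1 atm), Et3N, toluene, 90 °C
Reagents that add atoms: carbon monoxide, [C-]#[O+]
Why: Palladium-catalysed carbonylative lactonisation of an ortho-bromobenzylic alcohol (oxidative addition of zerovalent palladium into the C–Br bond, CO insertion, capture of the acylpalladium by the neighbouring hydroxyl) should close the phthalide without breaking the carbinol C–O bond, so the (S) centre is kept, and the basic medium leaves the spiroketal alone.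

Compound list
1 | (S)-butane-1,3-diol | C[C@H](O)CCO | starting material
2 | (S)-4-iodobutan-2-ol | C[C@H](O)CCI | intermediate
3 | (S)-triethyl[(4-iodobutan-2-yl)oxy]silane | C[C@H](O[Si](CC)(CC)CC)CCI | intermediate
4 | cyclobutanone | O=C1CCC1 | starting material
5 | RAMP, (R)-1-amino-2-(methoxymethyl)pyrrolidine | COC[C@H]1CCCN1N | starting material
6 | (R)-N-cyclobutylidene-2-(methoxymethyl)pyrrolidin-1-amine | COC[C@H]1CCCN1N=C1CCC1 | intermediate
7 | 6-bromohex-1-ene | C=CCCCCBr | starting material
8 | lithium azaenolate of 6 (not isolated) | COC[C@H]1CCCN1N([Li])C1=CCC1 | intermediate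
9 | (R)-N-[(2S)-2-(hex-5-en-1-yl)cyclobutylidene]-2-(methoxymethyl)pyrrolidin-1-amine (C=N geometry not defined) | COC[C@H]1CCCN1N=C1CC[C@@H]1CCCCC=C | intermediate
10 | (S)-2-(hex-5-en-1-yl)cyclobutan-1-one | C=CCCCC[C@H]1CCC1=O | intermediate
11 | Criegee perhydrate, (2S)-2-(hex-5-en-1-yl)-1-hydroperoxycyclobutan-1-ol (not isolated, C1 not defined) | C=CCCCC[C@H]1CCC1(O)OO | intermediate
12 | (S)-5-(hex-5-en-1-yl)oxolan-2-one | C=CCCCC[C@H]1CCC(=O)O1 | intermediate
13 | [(3S)-3-(triethylsilyloxy)butyl]lithium (not isolated) | C[C@H](O[Si](CC)(CC)CC)CC[Li] | intermediate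
14 | lithium (5S)-5-(hex-5-en-1-yl)-2-[(3S)-3-(triethylsilyloxy)butyl]oxolan-2-olate (not isolated, C2 not defined) | [Li]OC1(CC[C@H](C)O[Si](CC)(CC)CC)CC[C@H](CCCCC=C)O1 | intermediate
15 | (5S)-5-(hex-5-en-1-yl)-2-[(3S)-3-hydroxybutyl]oxolan-2-ol (not isolated, C2 not defined) | OC1(CC[C@H](C)O)CC[C@H](CCCCC=C)O1 | intermediate
16 | (2S,5S,7S)-2-(hex-5-en-1-yl)-7-methyl-1,6-dioxaspiro[4.4]nonane | C=CCCCC[C@H]1CC[C@]2(CC[C@H](C)O2)O1 | intermediate
17 | 2-bromo-3,5-dimethoxybenzaldehyde | COc1cc(OC)c(Br)c(C=O)c1 | starting material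
18 | diethyl{6-[(2S,5S,7S)-7-methyl-1,6-dioxaspiro[4.4]nonan-2-yl]hexyl}borane (not isolated) | CCB(CC)CCCCCC[C@H]1CC[C@]2(CC[C@H](C)O2)O1 | intermediate
19 | bis{6-[(2S,5S,7S)-7-methyl-1,6-dioxaspiro[4.4]nonan-2-yl]hexyl}zinc (not isolated) | [Zn](CCCCCC[C@H]1CC[C@]2(CC[C@H](C)O2)O1)CCCCCC[C@H]1CC[C@]2(CC[C@H](C)O2)O1 | intermediate
20 | (1S)-1-(2-bromo-3,5-dimethoxyphenyl)-7-[(2S,5S,7S)-7-methyl-1,6-dioxaspiro[4.4]nonan-2-yl]heptan-1-ol | COc1cc(OC)c(Br)c(c1)[C@@H](O)CCCCCC[C@H]1CC[C@]2(CC[C@H](C)O2)O1 | intermediate
21 | (3S)-5,7-dimethoxy-3-{6-[(2S,5S,7S)-7-methyl-1,6-dioxaspiro[4.4]nonan-2-yl]hexyl}-2-benzofuran-1(3H)-one | COc1cc(OC)c2c(c1)[C@H](CCCCCC[C@H]1CC[C@]3(CC[C@H](C)O3)O1)OC2=O | target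

Total step count: 9. Longest linear sequence: 7 steps (steps 3 to 9, from cyclobutanone).

Steps most likely to fail

Step 8. Only one of the two alkyl groups on zinc is transferred, so the advanced alkene must be used in excess. Boron–zinc exchange may also be incomplete, and the ortho-bromine may erode facial control. The fallback sets out from 16 and 17 and returns at 20. Aldehyde 17 is treated with CH2=CHMgBr to give racemic 1-(2-bromo-3,5-dimethoxyphenyl)prop-2-en-1-ol F1. Sharpless kinetic resolution (Ti(OiPr)4, L-(+)-diisopropyl tartrate, t-BuOOH, CH2Cl2, −20 °C) should consume the (R) enantiomer and leave (S)-1-(2-bromo-3,5-dimethoxyphenyl)prop-2-en-1-ol F2. Cross-metathesis of 16 with an excess of F2 (second-generation Grubbs catalyst, (H2IMes)(PCy3)Cl2Ru=CHPh, CH2Cl2, 40 °C) should give (1S,2E)-1-(2-bromo-3,5-dimethoxyphenyl)-7-[(2S,5S,7S)-7-methyl-1,6-dioxaspiro[4.4]nonan-2-yl]hept-2-en-1-ol F3. Diimide reduction (o-nitrobenzenesulfonylhydrazide, Et3N) then saturates the alkene without touching the C–Br or the benzylic C–O bond and gives 20.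

Step 7. A second addition of the alkyllithium may follow collapse of the lactolate, the silyl group may migrate from oxygen to carbon in the alkyllithium, and the C5 equilibrium may lie on the side of the unwanted epimer. The fallback sets out from 12 and returns at 16; it keeps ring A closed and makes C5 the nucleophile.
- Reduction of 12 (i-Bu2AlH, CH2Cl2, −78 °C) gives (5S)-5-(hex-5-en-1-yl)oxolan-2-ol F4.
- Exchange of the anomeric hydroxyl with benzenesulfinic acid (CaCl2, CH2Cl2) gives (5S)-5-(hex-5-en-1-yl)-2-(phenylsulfonyl)oxolane F5.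
- Deprotonation with n-BuLi (THF, −78 °C) and alkylation with iodide 3 gives (5S)-5-(hex-5-en-1-yl)-2-(phenylsulfonyl)-2-[(3S)-3-(triethylsilyloxy)butyl]oxolane F6.
- Aqueous acid then expels benzenesulfinate, removes the TES group and closes ring B to 16.

The position of the C5 equilibrium is inherent to the ring system and is met in either variant by separation and re-equilibration. If C5 should drift later, the same acid treatment can be applied to 21.

Step 9. Oxidative addition into the hindered, electron-rich C–Br bond may be slow, with competing β-hydride elimination from the palladium alkoxide (oxidation of the carbinol) and protodebromination. The fallback sets out from 20 and returns at 21. Treatment of 20 with t-BuLi (3 equiv, THF, −78 °C) deprotonates the hydroxyl and exchanges bromine for lithium, and CO2 then carboxylates the aryllithium. After a buffered work-up, 2-{(1S)-1-hydroxy-7-[(2S,5S,7S)-7-methyl-1,6-dioxaspiro[4.4]nonan-2-yl]heptyl}-4,6-dimethoxybenzoic acid F7 should lactonise to 21, on standing or with a carbodiimide.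

Further compounds
F1 | step 8 | racemic 1-(2-bromo-3,5-dimethoxyphenyl)prop-2-en-1-ol | COc1cc(OC)c(Br)c(c1)C(O)C=C
F2 | step 8 | (S)-1-(2-bromo-3,5-dimethoxyphenyl)prop-2-en-1-ol | COc1cc(OC)c(Br)c(c1)[C@@H](O)C=C
F3 | step 8 | (1S,2E)-1-(2-bromo-3,5-dimethoxyphenyl)-7-[(2S,5S,7S)-7-methyl-1,6-dioxaspiro[4.4]nonan-2-yl]hept-2-en-1-ol | COc1cc(OC)c(Br)c(c1)[C@@H](O)/C=C/CCCC[C@H]1CC[C@]2(CC[C@H](C)O2)O1
F4 | step 7 | (5S)-5-(hex-5-en-1-yl)oxolan-2-ol (C2 not defined) | C=CCCCC[C@H]1CCC(O)O1
F5 | step 7 | (5S)-5-(hex-5-en-1-yl)-2-(phenylsulfonyl)oxolane (C2 not defined) | C=CCCCC[C@H]1CCC(O1)S(=O)(=O)c1ccccc1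
F6 | step 7 | (5S)-5-(hex-5-en-1-yl)-2-(phenylsulfonyl)-2-[(3S)-3-(triethylsilyloxy)butyl]oxolane (C2 not defined) | C=CCCCC[C@H]1CCC(CC[C@H](C)O[Si](CC)(CC)CC)(O1)S(=O)(=O)c1ccccc1
F7 | step 9 | 2-{(1S)-1-hydroxy-7-[(2S,5S,7S)-7-methyl-1,6-dioxaspiro[4.4]nonan-2-yl]heptyl}-4,6-dimethoxybenzoic acid | COc1cc(OC)c(C(=O)O)c(c1)[C@@H](O)CCCCCC[C@H]1CC[C@]2(CC[C@H](C)O2)O1
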